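**Plan**

1. Retrosynthetic cuts: the lactone at C2′–O and C3′–C4′ (lactonisation, Claisen acylation of a C8 acetate arm), then C5–Cl, then both rings of the isochromenone at C4a–C8a and O2–C3 (isochromene numbering O2, C1, C3–C8a; primes for the lactone).
2. Enabling feature: carbocycle and pyran share the C4a–C8a bond, C4a is β to the C6 ketone and C8a is α to C1, an aldehyde carbon once O2–C3 is cut. The chain OHC(1)–C8a–C8–C7–C6(=O)–C5≡C4a–C4≡C3 can therefore fold into both rings.
3. The acyclic aldehyde–diynone is cut at C6–C5 (diynide plus dioxolanone carbonyl), at C7–C8 (enolate Michael addition) and, in the side chain, at the diyne–diene bond (Negishi) and the two C=C bonds (Wittig, Takai).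
4. Forward order: chain first (side-chain diyne 9, dioxolanone adduct 17, their union and unmasking to aldehyde 21), then the carbocycle and in the same flask the pyran (step 10), then C5 chlorination, C3′ acylation and the lactone ring last.
5. Stereochemistry: C7 from (R)-lactic acid by self-regeneration through the cis-dioxolanone; C8 from the lithium-bridged Michael transition state of the (E)-enoate; the side-chain centre from (S)-2-methylbutan-1-ol; C6′ from ethyl (S)-3-hydroxybutanoate; C3′ is labile.

Key step: step 10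

Assumption: C3′ lies between the two lactone carbonyl groups and epimerises through its enol, so the (R) configuration written for the target is taken to be the one the keto form adopts at equilibrium and no step tries to fix it kinetically.

Step 1
Reactants: 1 (S)-2-methylbutan-1-ol
Product: 2 (S)-2-methylbutanal
Conditions: TEMPO (5 mol%), PhI(OAc)2 (1.1 equiv), CH2Cl2, 0 °C to rt; NaHCO3 wash, solution used directly
Reagents that add atoms: none
Why: Oxoammonium-mediated (TEMPO/PhI(OAc)2) oxidation of a primary alcohol stops at the aldehyde under non-basic conditions, so the α-stereocentre is not enolised, and the volatile aldehyde is carried on in solution.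

Step 2
Reactants: 2 (S)-2-methylbutanal, 3 2-(triphenylphosphoranylidene)propanal
Product: 4 (2E,4S)-2,4-dimethylhex-2-enal
Conditions: 3 (1.2 equiv), CH2Cl2, reflux
Reagents that add atoms: none
Why: Wittig olefination with a stabilised formyl ylide is (E)-selective for trisubstituted enals, needs no base that could epimerise 2, and the hindered α-methyl enal formed should react with the ylide far more slowly than 2.

Step 3
Reactants: 4 (2E,4S)-2,4-dimethylhex-2-enal
Product: 5 (1E,3E,5S)-1-iodo-3,5-dimethylhepta-1,3-diene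
Conditions: CrCl2 (6 equiv), CHI3 (2 equiv), THF, 0 °C
Reagents that add atoms: iodoform, IC(I)I
Why: Takai olefination: the gem-dichromium species generated from CHI3 and CrCl2 adds to the aldehyde and eliminates to the (E)-alkenyl iodide, a reaction that is routine for enals and touches neither the trisubstituted alkene nor the remote stereocentre.

Step 4
Reactants: 6 1,4-bis(trimethylsilyl)buta-1,3-diyne, 5 (1E,3E,5S)-1-iodo-3,5-dimethylhepta-1,3-diene
Product: 9 trimethyl[(5E,7E,9S)-7,9-dimethylundeca-5,7-dien-1,3-diyn-1-yl]silane, via lithium 4-(trimethylsilyl)buta-1,3-diyn-1-ide 7 (not isolated), via bromo[4-(trimethylsilyl)buta-1,3-diyn-1-yl]zinc 8 (not isolated)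
Conditions: 6 (1.5 equiv), MeLi·LiBr (1.5 equiv), THF, −78 °C to rt; ZnBr2 (1.6 equiv), 0 °C; 5, Pd(PPh3)4 (5 mol%), rt
Reagents that add atoms: none
Why: MeLi·LiBr removes one silyl group of 6 selectively, and Negishi coupling of the resulting diynylzinc with the alkenyl iodide (Pd(PPh3)4, zerovalent palladium) retains the (E)-geometry and avoids the copper and amine that promote diyne homocoupling.

Step 5
Reactants: 10 (R)-lactic acid, 11 pivalaldehyde
Product: 12 (2R,5R)-2-tert-butyl-5-methyl-1,3-dioxolan-4-one
Conditions: 11 (1.2 equiv), TsOH·H2O (cat.), H2SO4 (cat.), pentane, reflux, Dean–Stark; recrystallisation from pentane at −78 °C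
Reagents that add atoms: none
Why: Acid-catalysed acetalisation under equilibrating conditions favours the cis-dioxolanone, which is purified by crystallisation and stores the lactate configuration in the new acetal centre (first stage of self-regeneration of stereocentres).

Step 6
Reactants: 13 4,4-diethoxybut-1-ene, 14 methyl acrylate
Product: 15 methyl (2E)-5,5-diethoxypent-2-enoate
Conditions: 14 (3 equiv), second-generation Grubbs catalyst (H2IMes)(PCy3)Cl2Ru=CHPh (2 mol%), CH2Cl2, 40 °C
Reagents that add atoms: none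
Why: Olefin cross-metathesis between an unhindered terminal alkene and an excess of acrylate gives the hetero-coupled (E)-enoate selectively, and the acetal is inert to the ruthenium carbene.

Step 7
Reactants: 12 (2R,5R)-2-tert-butyl-5-methyl-1,3-dioxolan-4-one, 15 methyl (2E)-5,5-diethoxypent-2-enoate
Product: 17 methyl (3R)-3-[(2R,4S)-2-tert-butyl-4-methyl-5-oxo-1,3-dioxolan-4-yl]-5,5-diethoxypentanoate, via lithium (2R)-2-tert-butyl-5-methyl-1,3-dioxol-4-olate 16 (not isolated)
Conditions: LiN(i-Pr)2 (1.05 equiv), THF, −78 °C; 15 (1.1 equiv), −78 °C; AcOH, −78 °C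
Reagents that add atoms: none
Why: Michael addition of the dioxolanone lithium enolate: the enoate approaches the face opposite to the tert-butyl group, which fixes C7 with overall retention of the lactate configuration, and C8 is set in a lithium-bridged closed transition state in which the ester carbonyl of the (E)-enoate lies over the enolate oxygen so that the β-hydrogen, not the acetal chain, faces the dioxolanone ring, in line with the high diastereoselectivity known for additions of such enolates to nitroalkenes and enones.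

Step 8
Reactants: 9 trimethyl[(5E,7E,9S)-7,9-dimethylundeca-5,7-dien-1,3-diyn-1-yl]silane, 17 methyl (3R)-3-[(2R,4S)-2-tert-butyl-4-methyl-5-oxo-1,3-dioxolan-4-yl]-5,5-diethoxypentanoate
Product: 19 methyl (3R,4S,10E,12E,14S)-3-(2,2-diethoxyethyl)-4-hydroxy-4,12,14-trimethyl-5-oxohexadeca-10,12-dien-6,8-diynoate, via lithium (5E,7E,9S)-7,9-dimethylundeca-5,7-dien-1,3-diyn-1-ide 18 (not isolated)
Conditions: 9 (1.3 equiv), MeLi·LiBr (1.25 equiv), THF, −78 °C to rt; 17, THF, −78 °C; AcOH, −78 °C to rt; crude product used at once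
Reagents that add atoms: none
Why: Addition of a lithium acetylide to an activated lactone: desilylative lithiation of 9 gives diynide 18, which adds once to the acylal-type dioxolanone carbonyl while the methyl ester is inert at −78 °C, and the tetrahedral lithium alkoxide survives until the cold acidic quench, when it releases pivalaldehyde and the α-hydroxy ynone without exposing a free alkoxide to the ester or the ynone.

Step 9
Reactants: 19 methyl (3R,4S,10E,12E,14S)-3-(2,2-diethoxyethyl)-4-hydroxy-4,12,14-trimethyl-5-oxohexadeca-10,12-dien-6,8-diynoate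
Product: 21 methyl (3R,4S,10E,12E,14S)-4,12,14-trimethyl-5-oxo-3-(2-oxoethyl)-4-(triethylsilyloxy)hexadeca-10,12-dien-6,8-diynoate, via N-(1-ethoxyalkyl)-2,4,6-trimethylpyridinium triflate 20 (not isolated)
Conditions: Et3SiOTf (3.5 equiv), 2,4,6-collidine (5 equiv), CH2Cl2, −78 to 0 °C; H2O, 0 °C to rt
Reagents that add atoms: triethylsilyl trifluoromethanesulfonate, CC[Si](CC)(CC)OS(=O)(=O)C(F)(F)F; water, O
Why: Silyl triflate/collidine chemistry does two known jobs in one flask: it silylates the hindered tertiary alcohol and converts the diethyl acetal into an N,O-acetal pyridinium salt that water hydrolyses to the aldehyde, a cleavage that spares silyl ethers, the ester and the diynone and avoids aqueous acid.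

Step 10
Reactants: 21 methyl (3R,4S,10E,12E,14S)-4,12,14-trimethyl-5-oxo-3-(2-oxoethyl)-4-(triethylsilyloxy)hexadeca-10,12-dien-6,8-diynoate
Product: 23 methyl 2-[(7S,8S)-3-[(1E,3E,5S)-3,5-dimethylhepta-1,3-dien-1-yl]-7-methyl-6-oxo-7-(triethylsilyloxy)-7,8-dihydro-6H-isochromen-8-yl]acetate, via 4-formyl-3-alkynylcyclohex-2-enone 22 (not isolated)
Conditions: Bn2NH·CF3CO2H (0.3 equiv), toluene (0.02 M), 40 °C; then Ph3PAuNTf2 (5 mol%), rt
Reagents that add atoms: none
Why: The dibenzylammonium salt converts the unhindered aldehyde into its enamine, whose nucleophilic carbon C8a adds to C4a, the β-carbon of the ynone, in a 6-endo-dig closure (C4a–C8a bond, carbocycle), and protonation at C5 with hydrolysis gives the cross-conjugated enone 22 that carries the 2-alkynyl aldehyde unit. Cationic monovalent gold (Ph3PAuNTf2) then activates the remaining alkyne, the aldehyde oxygen attacks C3 in a second 6-endo-dig closure (O2–C3 bond, pyran), and loss of the C8a proton with protodeauration at C4 leaves the C1=C8a, C3=C4, C4a=C5 trienone. The closest known reactions are amine-mediated 6-endo-dig Michael cyclisations onto ynones (carbonyl-tethered alkynones, β-amino and β-hydroxy ynones) and the gold-catalysed cycloisomerisation of 2-alkynyl enals and 2-alkynylbenzaldehydes to pyrans and pyrylium ions. No new stereocentre survives, since C8a ends sp2, and C7 and C8 cannot be epimerised because C7 is quaternary and the C8 hydrogen is not α to a carbonyl group. The step needs C- rather than O-attack at C4a and 1,4- rather than 1,6-addition: the silyl ether on the C7 oxygen removes the only oxygen nucleophile that could close a furanone, attack at C3 would demand an eight-membered ring, and the weakly nucleophilic, largely protonated dibenzylamine is chosen to condense with the aldehyde faster than it adds to the diynone. In the gold stage 6-endo attack at C3 should beat 5-exo attack at C4 because C3 is the δ-position of the enynone and carries the cation-stabilising dienyl group.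

Step 11
Reactants: 23 methyl 2-[(7S,8S)-3-[(1E,3E,5S)-3,5-dimethylhepta-1,3-dien-1-yl]-7-methyl-6-oxo-7-(triethylsilyloxy)-7,8-dihydro-6H-isochromen-8-yl]acetate
Product: 24 methyl 2-[(7S,8S)-5-chloro-3-[(1E,3E,5S)-3,5-dimethylhepta-1,3-dien-1-yl]-7-methyl-6-oxo-7-(triethylsilyloxy)-7,8-dihydro-6H-isochromen-8-yl]acetate
Conditions: N-chlorosuccinimide (1.05 equiv), MeCN, 0 °C to rt
Reagents that add atoms: N-chlorosuccinimide, O=C1CCC(=O)N1Cl
Why: Electrophilic chlorination with N-chlorosuccinimide occurs at C5, the α-carbon of the vinylogous ester and the terminus of both dienol ether systems (O2–C1=C8a–C4a=C5 and O2–C3=C4–C4a=C5), as in the C5 halogenation of azaphilone pigments, and should be faster than attack on the unactivated dienyl chain.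

Step 12
Reactants: 25 ethyl (S)-3-hydroxybutanoate
Product: 26 ethyl (3S)-3-(triethylsilyloxy)butanoate
Conditions: Et3SiCl (1.2 equiv), imidazole (2 equiv), CH2Cl2, 0 °C to rt
Reagents that add atoms: chlorotriethylsilane, CC[Si](Cl)(CC)CC
Why: Silylation of a secondary alcohol with a chlorosilane and imidazole is routine and leaves the stereocentre untouched.

Step 13
Reactants: 26 ethyl (3S)-3-(triethylsilyloxy)butanoate
Product: 27 (3S)-N-methoxy-N-methyl-3-(triethylsilyloxy)butanamide
Conditions: MeNH(OMe)·HCl (1.5 equiv), i-PrMgCl (3 equiv), THF, −20 to 0 °C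
Reagents that add atoms: N,O-dimethylhydroxylamine hydrochloride, CNOC.Cl
Why: Direct ester-to-Weinreb amide conversion with the chloromagnesium amide of N,O-dimethylhydroxylamine runs below 0 °C, where neither elimination of the β-silyloxy group nor loss of the silyl ether is expected.

Step 14
Reactants: 24 methyl 2-[(7S,8S)-5-chloro-3-[(1E,3E,5S)-3,5-dimethylhepta-1,3-dien-1-yl]-7-methyl-6-oxo-7-(triethylsilyloxy)-7,8-dihydro-6H-isochromen-8-yl]acetate, 27 (3S)-N-methoxy-N-methyl-3-(triethylsilyloxy)butanamide
Product: 29 methyl (5S)-2-[(7S,8S)-5-chloro-3-[(1E,3E,5S)-3,5-dimethylhepta-1,3-dien-1-yl]-7-methyl-6-oxo-7-(triethylsilyloxy)-7,8-dihydro-6H-isochromen-8-yl]-3-oxo-5-(triethylsilyloxy)hexanoate, via lithium enolate of the methyl ester 28 (not isolated)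
Conditions: LiN(SiMe3)2 (1.1 equiv), THF, −78 °C; 27 (1.5 equiv), −78 to −30 °C; AcOH, −78 °C
Reagents that add atoms: none
Why: Crossed Claisen condensation: the ester α-CH2 is the only site that LiN(SiMe3)2 can deprotonate (C7 is quaternary and C5 carries chlorine), and the Weinreb amide acylates the enolate only once because the chelated tetrahedral adduct persists until the quench, so no second equivalent of base and no acyl halide is needed; the C3′ centre forms as a mixture that equilibrates later.

Step 15
Reactants: 29 methyl (5S)-2-[(7S,8S)-5-chloro-3-[(1E,3E,5S)-3,5-dimethylhepta-1,3-dien-1-yl]-7-methyl-6-oxo-7-(triethylsilyloxy)-7,8-dihydro-6H-isochromen-8-yl]-3-oxo-5-(triethylsilyloxy)hexanoate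
Product: 32 (3R,6S)-3-[(7S,8S)-5-chloro-3-[(1E,3E,5S)-3,5-dimethylhepta-1,3-dien-1-yl]-7-hydroxy-7-methyl-6-oxo-7,8-dihydro-6H-isochromen-8-yl]-6-methyloxane-2,4-dione (CNP0584120.1), via δ-hydroxy β-keto ester 30 (not isolated), via C7-O-triethylsilyl lactone 31 (not isolated)
Conditions: HF·pyridine, pyridine, THF, 0 °C to rt
Reagents that add atoms: none
Why: Fluoride-mediated desilylation is staged by sterics: the secondary silyl ether falls first and the freed hydroxyl closes the six-membered lactone on the β-keto ester with loss of methanol while the hindered tertiary C7 silyl ether still blocks the competing γ-lactone, then the tertiary ether is cleaved at room temperature and C3′ settles by enolisation.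

**Compound list**

1 | (S)-2-methylbutan-1-ol | CC[C@H](C)CO | starting material
2 | (S)-2-methylbutanal | CC[C@H](C)C=O | intermediate
3 | 2-(triphenylphosphoranylidene)propanal | CC(C=O)=P(c1ccccc1)(c1ccccc1)c1ccccc1 | starting material
4 | (2E,4S)-2,4-dimethylhex-2-enal | CC[C@H](C)/C=C(C)/C=O | intermediate
5 | (1E,3E,5S)-1-iodo-3,5-dimethylhepta-1,3-diene | CC[C@H](C)/C=C(C)/C=C/I | intermediate
6 | 1,4-bis(trimethylsilyl)buta-1,3-diyne | C[Si](C)(C)C#CC#C[Si](C)(C)C | starting material
7 | lithium 4-(trimethylsilyl)buta-1,3-diyn-1-ide | [Li]C#CC#C[Si](C)(C)C | intermediate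
8 | bromo[4-(trimethylsilyl)buta-1,3-diyn-1-yl]zinc | Br[Zn]C#CC#C[Si](C)(C)C | intermediate
9 | trimethyl[(5E,7E,9S)-7,9-dimethylundeca-5,7-dien-1,3-diyn-1-yl]silane | C[Si](C)(C)C#CC#C/C=C/C(C)=C/[C@@H](C)CC | intermediate
10 | (R)-lactic acid | C[C@@H](O)C(=O)O | starting material
11 | pivalaldehyde (2,2-dimethylpropanal) | CC(C)(C)C=O | starting material
12 | (2R,5R)-2-tert-butyl-5-methyl-1,3-dioxolan-4-one | C[C@H]1O[C@@H](C(C)(C)C)OC1=O | intermediate
13 | 4,4-diethoxybut-1-ene | C=CCC(OCC)OCC | starting material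
14 | methyl acrylate | C=CC(=O)OC | starting material
15 | methyl (2E)-5,5-diethoxypent-2-enoate | CCOC(C/C=C/C(=O)OC)OCC | intermediate
16 | lithium (2R)-2-tert-butyl-5-methyl-1,3-dioxol-4-olate | CC1=C(O[Li])O[C@H](C(C)(C)C)O1 | intermediate
17 | methyl (3R)-3-[(2R,4S)-2-tert-butyl-4-methyl-5-oxo-1,3-dioxolan-4-yl]-5,5-diethoxypentanoate | COC(=O)C[C@@H](CC(OCC)OCC)[C@]1(C)O[C@@H](C(C)(C)C)OC1=O | intermediate
18 | lithium (5E,7E,9S)-7,9-dimethylundeca-5,7-dien-1,3-diyn-1-ide | [Li]C#CC#C/C=C/C(C)=C/[C@@H](C)CC | intermediate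
19 | methyl (3R,4S,10E,12E,14S)-3-(2,2-diethoxyethyl)-4-hydroxy-4,12,14-trimethyl-5-oxohexadeca-10,12-dien-6,8-diynoate | COC(=O)C[C@@H](CC(OCC)OCC)[C@](C)(O)C(=O)C#CC#C/C=C/C(C)=C/[C@@H](C)CC | intermediate
20 | methyl (3R,4S,10E,12E,14S)-3-[2-ethoxy-2-(2,4,6-trimethylpyridin-1-ium-1-yl)ethyl]-4,12,14-trimethyl-5-oxo-4-(triethylsilyloxy)hexadeca-10,12-dien-6,8-diynoate trifluoromethanesulfonate (both configurations at the N,O-acetal carbon) | COC(=O)C[C@@H](CC(OCC)[n+]1c(C)cc(C)cc1C)[C@](C)(O[Si](CC)(CC)CC)C(=O)C#CC#C/C=C/C(C)=C/[C@@H](C)CC.[O-]S(=O)(=O)C(F)(F)F | intermediate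
21 | methyl (3R,4S,10E,12E,14S)-4,12,14-trimethyl-5-oxo-3-(2-oxoethyl)-4-(triethylsilyloxy)hexadeca-10,12-dien-6,8-diynoate | COC(=O)C[C@@H](CC=O)[C@](C)(O[Si](CC)(CC)CC)C(=O)C#CC#C/C=C/C(C)=C/[C@@H](C)CC | intermediate
22 | methyl 2-[(1S,2S)-5-[(3E,5E,7S)-5,7-dimethylnona-3,5-dien-1-yn-1-yl]-6-formyl-2-methyl-3-oxo-2-(triethylsilyloxy)cyclohex-4-en-1-yl]acetate (both C6 epimers) | COC(=O)C[C@@H]1[C@](C)(O[Si](CC)(CC)CC)C(=O)C=C(C#C/C=C/C(C)=C/[C@@H](C)CC)C1C=O | intermediate
23 | methyl 2-[(7S,8S)-3-[(1E,3E,5S)-3,5-dimethylhepta-1,3-dien-1-yl]-7-methyl-6-oxo-7-(triethylsilyloxy)-7,8-dihydro-6H-isochromen-8-yl]acetate | CC[C@H](C)/C=C(C)/C=C/C1=CC2=CC(=O)[C@@](C)(O[Si](CC)(CC)CC)[C@@H](CC(=O)OC)C2=CO1 | intermediate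
24 | methyl 2-[(7S,8S)-5-chloro-3-[(1E,3E,5S)-3,5-dimethylhepta-1,3-dien-1-yl]-7-methyl-6-oxo-7-(triethylsilyloxy)-7,8-dihydro-6H-isochromen-8-yl]acetate | CC[C@H](C)/C=C(C)/C=C/C1=CC2=C(Cl)C(=O)[C@@](C)(O[Si](CC)(CC)CC)[C@@H](CC(=O)OC)C2=CO1 | intermediate
25 | ethyl (S)-3-hydroxybutanoate | CCOC(=O)C[C@H](C)O | starting material
26 | ethyl (3S)-3-(triethylsilyloxy)butanoate | CCOC(=O)C[C@H](C)O[Si](CC)(CC)CC | intermediate
27 | (3S)-N-methoxy-N-methyl-3-(triethylsilyloxy)butanamide | CON(C)C(=O)C[C@H](C)O[Si](CC)(CC)CC | intermediate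
28 | lithium 2-[(7S,8S)-5-chloro-3-[(1E,3E,5S)-3,5-dimethylhepta-1,3-dien-1-yl]-7-methyl-6-oxo-7-(triethylsilyloxy)-7,8-dihydro-6H-isochromen-8-yl]-1-methoxyethen-1-olate | CC[C@H](C)/C=C(C)/C=C/C1=CC2=C(Cl)C(=O)[C@@](C)(O[Si](CC)(CC)CC)[C@@H](C=C(O[Li])OC)C2=CO1 | intermediate
29 | methyl (5S)-2-[(7S,8S)-5-chloro-3-[(1E,3E,5S)-3,5-dimethylhepta-1,3-dien-1-yl]-7-methyl-6-oxo-7-(triethylsilyloxy)-7,8-dihydro-6H-isochromen-8-yl]-3-oxo-5-(triethylsilyloxy)hexanoate (both C2 epimers) | CC[C@H](C)/C=C(C)/C=C/C1=CC2=C(Cl)C(=O)[C@@](C)(O[Si](CC)(CC)CC)[C@@H](C(C(=O)OC)C(=O)C[C@H](C)O[Si](CC)(CC)CC)C2=CO1 | intermediate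
30 | methyl (5S)-2-[(7S,8S)-5-chloro-3-[(1E,3E,5S)-3,5-dimethylhepta-1,3-dien-1-yl]-7-methyl-6-oxo-7-(triethylsilyloxy)-7,8-dihydro-6H-isochromen-8-yl]-5-hydroxy-3-oxohexanoate | CC[C@H](C)/C=C(C)/C=C/C1=CC2=C(Cl)C(=O)[C@@](C)(O[Si](CC)(CC)CC)[C@@H](C(C(=O)OC)C(=O)C[C@H](C)O)C2=CO1 | intermediate
31 | (6S)-3-[(7S,8S)-5-chloro-3-[(1E,3E,5S)-3,5-dimethylhepta-1,3-dien-1-yl]-7-methyl-6-oxo-7-(triethylsilyloxy)-7,8-dihydro-6H-isochromen-8-yl]-6-methyloxane-2,4-dione | CC[C@H](C)/C=C(C)/C=C/C1=CC2=C(Cl)C(=O)[C@@](C)(O[Si](CC)(CC)CC)[C@@H](C3C(=O)C[C@H](C)OC3=O)C2=CO1 | intermediate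
32 | (3R,6S)-3-[(7S,8S)-5-chloro-3-[(1E,3E,5S)-3,5-dimethylhepta-1,3-dien-1-yl]-7-hydroxy-7-methyl-6-oxo-7,8-dihydro-6H-isochromen-8-yl]-6-methyloxane-2,4-dione (CNP0584120.1) | CC[C@H](C)/C=C(C)/C=C/C1=CC2=C(Cl)C(=O)[C@@](C)(O)[C@@H]([C@@H]3C(=O)C[C@H](C)OC3=O)C2=CO1 | target

**Step count and risks**

Total step count: 15. Longest linear sequence: 10 steps (steps 1, 2, 3, 4, 8, 9, 10, 11, 14, 15, from (S)-2-methylbutan-1-ol).

Most likely to fail, in this order:

Step 10. The secondary amine may add to the electron-poor diynone or be held back as a push–pull dienamine of 22, and the enamine reaches C4a only through a bent 6-endo geometry, so oligomerisation of the diynone can outrun the first ring closure. The fallback sets out from 21 and comes back at 23; it moves the activation from the donor to the acceptor. Aldehyde 21 would be treated with t-BuMe2SiOTf and i-Pr2NEt (CH2Cl2, −78 °C) to give its tert-butyldimethylsilyl enol ether F1. F1 would then be exposed to Ph3PAuNTf2 (5 mol%) in CH2Cl2 containing two equivalents of water. π-Activation of the ynone alkyne lets the enol ether carbon attack C4a anti to gold, which is the known gold-catalysed carbocyclisation of silyl enol ethers onto alkynes and needs no allenolate. Hydrolytic loss of the silyl group and protodeauration give 22, and the same complex closes the pyran to 23.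

Step 7. Facial selectivity at the β-carbon of the enoate (C8) may be poor or reversed if more open transition states compete with the lithium-bridged one. The fallback sets out from 12 and comes back at 17; it uses acceptor geometry as the control element. Swern oxidation of commercial 3,3-diethoxypropan-1-ol would give 3,3-diethoxypropanal F2. Ando olefination of F2 (methyl (diphenoxyphosphoryl)acetate, NaH, THF, −78 °C) would give methyl (2Z)-5,5-diethoxypent-2-enoate F3. Enolate 16 would be added to F3 under the conditions of step 7. Whatever transition-state family operates, changing (E) to (Z) exchanges the hydrogen and the acetal chain at the β-carbon, so the C8 epimer that is under-produced from 15 should be the one favoured from F3, namely 17.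

Step 14. Acylation of the hindered ester enolate may be slow, which leaves time for proton transfer to the amide or for attack of the enolate on the electrophilic C1 of a second molecule. The fallback sets out from 24 and 26 and comes back at 29; it replaces acyl transfer by aldol addition and oxidation. Ester 26 would be reduced with (i-Bu)2AlH (CH2Cl2, −78 °C) to (3S)-3-(triethylsilyloxy)butanal F4. Enolate 28, generated as in step 14, should add to F4 within minutes at −78 °C to give β-hydroxy ester F5 as a mixture at the two new centres. Dess–Martin periodinane (NaHCO3, CH2Cl2) would oxidise F5 to β-keto ester 29.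

**Further compounds**

F1 | step 10 | methyl (3S,4S,10E,12E,14S)-3-[2-(tert-butyldimethylsilyloxy)ethenyl]-4,12,14-trimethyl-5-oxo-4-(triethylsilyloxy)hexadeca-10,12-dien-6,8-diynoate | COC(=O)C[C@@H](C=CO[Si](C)(C)C(C)(C)C)[C@](C)(O[Si](CC)(CC)CC)C(=O)C#CC#C/C=C/C(C)=C/[C@@H](C)CC
F2 | step 7 | 3,3-diethoxypropanal | CCOC(CC=O)OCC
F3 | step 7 | methyl (2Z)-5,5-diethoxypent-2-enoate | CCOC(C/C=C\C(=O)OC)OCC
F4 | step 14 | (3S)-3-(triethylsilyloxy)butanal | O=CC[C@H](C)O[Si](CC)(CC)CC
F5 | step 14 | methyl (5S)-2-[(7S,8S)-5-chloro-3-[(1E,3E,5S)-3,5-dimethylhepta-1,3-dien-1-yl]-7-methyl-6-oxo-7-(triethylsilyloxy)-7,8-dihydro-6H-isochromen-8-yl]-3-hydroxy-5-(triethylsilyloxy)hexanoate | CC[C@H](C)/C=C(C)/C=C/C1=CC2=C(Cl)C(=O)[C@@](C)(O[Si](CC)(CC)CC)[C@@H](C(C(=O)OC)C(O)C[C@H](C)O[Si](CC)(CC)CC)C2=CO1
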